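## The problem

Rhamnetin 3,5,4'-tri-O-sulfate (24) is a flavonol: a 4H-chromen-4-one (rings A and C fused through C4a–C8a) with the catechol ring B on C2 and an oxygen on C3. It has no stereocentre, so there is nothing to relay or control in space; the difficulty lies in five oxygens with three different fates. O7 is a methyl ether, O3' stays a free phenol, and O3, O5 and O4' are sulfate monoesters. The two neighbouring oxygens of ring B must therefore be told apart, and the three hydroxyls to be sulfated must be unveiled together while O3' stays masked. Aryl and enol sulfate monoesters are highly polar and are lost under acid, so they must come at the very end and only a neutral step may follow them. The 5-hydroxyl is hydrogen-bonded to the C4 carbonyl and is the least willing of the three to take a sulfate. The C3 oxygen should already be present when ring C is closed, because adding it to a finished flavone costs oxidation steps. The feature that allows a short, convergent assembly is that C8a and C4a are neighbours on ring A and bear O1 and the C4 carbonyl. Such an ortho oxygen/acyl pair is what an aryne leaves after taking up an oxygen nucleophile and then an acyl electrophile, and the C5 oxygen next to C4a decides which aryne carbon receives which.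

## Retrosynthesis

**Endgame.** Target 24 is traced back to its 3'-O-benzyl ether 23 by cutting one benzylic C–O bond, because hydrogenolysis is neutral and leaves sulfate salts alone. Compound 23 goes back to triol 22 by cutting the three O–S bonds, and 22 to the fully protected flavonol 21. In 21 the three oxygens to be sulfated carry the same methoxymethyl (MOM) acetal and O3' alone carries benzyl. One acid step then exposes exactly the hydroxyls that must be sulfated, which is simpler than any attempt at selective sulfation of a tetrol. The forward steps must remove acetals without touching the benzyl ether and must push sulfation onto the chelated 5-hydroxyl.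

**Ring C.** Flavonol 21 is cut at O1–C8a and C4–C4a. This divides it into silyl triflate 9, the aryne precursor for ring A, and β-keto ester 17, which holds O1, C2 with ring B, C3 with its oxygen, and C4 as a methyl ester. The neighbouring cuts are less attractive:
- Cutting O1–C2 (the classical flavone logic) leads to an ortho-hydroxyaryl ketone of ring A and either a later C3 oxidation or an awkward α-alkoxy ketone.
- Cutting C2=C3 or C4a–C5 gives longer linear sequences (see the next section).

The chosen cut is the most convergent: each fragment carries one aromatic ring and is four or five steps from catalogue compounds, and C3 arrives oxygenated. The forward reaction has four requirements: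
- the enolate must react through oxygen and not carbon;
- the oxygen must add at the aryne carbon remote from the MOM ether;
- the enolate oxygen and the ester must be cis;
- the aryl anion must close onto the ester before it is protonated.

**Aryne precursor.** Triflate 9 is cut at C–Si and O–S and traced through silyl carbamate 7 and carbamate 3 to phenol 2, the mono-MOM ether of symmetric 5-methoxyresorcinol (1). The carbamate and the MOM ether both flank the carbon that must be silylated, so directed metalation puts silicon where the aryne needs it. The carbamate oxygen then becomes the triflate. The alternative, halogenating 1 at the carbon between its hydroxyls, runs against the innate preference of the ring.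

**Keto ester.** Compound 17 is cut between the ketone carbon and the α-carbon, giving aldol 16 and from it aldehyde 12 and MOM-glycolate 14. Aldol addition followed by oxidation is preferred to a crossed Claisen condensation on the corresponding methyl benzoate: that electron-rich ester is a poor acceptor for a glycolate enolate that also condenses with itself. Aldehyde 12 comes from 3,4-dihydroxybenzaldehyde (10) through 11, using the higher acidity of the 4-hydroxyl to place MOM there and benzyl on O3. Ester 14 comes from methyl glycolate (13).

## Roads not taken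

**Alternative 1:** Ring C is cut at C2=C3.
- *Forward step.* Ring A carries an α-alkoxy acyl phosphorane on C4a and the ring B aroyl ester on the ortho oxygen, as in A2. The ylide carbon (C3) attacks the ester carbonyl (C2) and Ph3PO is lost, giving chromone A1.
- *Merits.* O1–C8a is bought with the phenol, there is no ambident nucleophile, and intramolecular olefination of an ester carbonyl by an acyl phosphorane is a known way to chromones. In certainty of ring closure this road is better than the chosen one.
- *Weak points.* The ylide carbon is fully substituted and oxygen-bearing, and it must attack an electron-rich aryl ester. Base can instead trigger a Baker–Venkataraman-type acyl shift. Precursor A2 needs a fully differentiated 2-acyl-1,3,5-trioxygenated benzene, then α-alkoxylation and phosphonium formation in a long linear sequence. The 2-(trimethylsilyl)ethyl group on O3 needs its own deprotection.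
- *Comparison.* The chosen plan offers two short fragments joined late, a ring A pattern drawn from a symmetric resorcinol, and one acetal for all three oxygens to be sulfated. It pays for this with the uncertain O-arylation.

**Alternative 2:** Ring B is cut at C2'–C3' and C1'–C6'.
- *Forward step.* 2-Ethynylchromone A4 and 3-(methoxymethoxy)furan A5 undergo [4+2] cycloaddition. The oxygen-bridged adduct opens and aromatises so that the furan oxygen becomes the 3'-hydroxyl, giving A3.
- *Merits.* The two catechol oxygens are differentiated by construction, which the chosen plan achieves only through a selective alkylation (step 5). Benzylation of A3 would give 21, so the endgame would be shared.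
- *Weak points.* The road builds the one ring that can be bought and leaves ring C with its C3 oxygen to be made by some other method on the way to A4. The furan A5 is electron-rich and labile, A4 is a conjugate acceptor prone to side reactions, and both the cycloaddition and the bridge opening must be regioselective.
- *Comparison.* Against the inherent 3'/4' differentiation, the chosen plan sets a well-precedented regioselective etherification and a much shorter route that forms ring C directly.

**Alternative 3:** Ring A is cut at C4a–C5.
- *Forward step.* Heating cyclobutenone A7 opens it to a dienylketene. The ketene carbon closes by 6π-electrocyclisation onto the pyranone carbon that becomes C4a, and tautomerisation gives 5-hydroxyflavonol A6.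
- *Merits.* The ring A pattern is fixed by connectivity, and there is neither an aryne nor an ambident nucleophile. In these two respects it is cleaner than the chosen plan.
- *Weak points.* The third π component is a double bond of a 4-pyranone, a vinylogous ester that loses conjugation on closure. Only the ketene formed by inward rotation of the pyranone substituent can cyclise. A7 needs a monocyclic 2-aryl-3-alkoxy-4-pyranone with a cyclobutenone on C6, itself a long synthesis. The free 5-hydroxyl of A6 is no gain, since O5 shares the fate of O3 and O4'.
- *Comparison.* Both roads go beyond precedent in their key step. The chosen one does so with simpler fragments and fewer steps, and its failure mode can be bypassed by classical chemistry from the same aldehyde.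

Key step: step 10

Assumption: the sulfate monoesters 23 and 24 are drawn in the acid form of the target structure; in the flask and on isolation they would be ammonium or sodium salts (cation exchange), which changes neither the route nor the step count.

## Route

Step 1
Reactants: 1 5-methoxyresorcinol (5-methoxybenzene-1,3-diol)
Product: 2 3-methoxy-5-(methoxymethoxy)phenol
Conditions: NaH (1.0 equiv), DMF, 0 °C; MOMCl (1.0 equiv), 0 °C → rt
Reagents that add atoms: chloromethyl methyl ether (MOMCl), COCCl
Why: Williamson etherification of the monophenoxide; the two hydroxyls are equivalent, so only the degree of alkylation is at issue, and the statistical by-products (diol and bis-ether) are separated and the diol returned.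

Step 2
Reactants: 2 3-methoxy-5-(methoxymethoxy)phenol
Product: 3 3-methoxy-5-(methoxymethoxy)phenyl N-(propan-2-yl)carbamate
Conditions: i-PrNCO, Et3N (cat.), CH2Cl2, rt
Reagents that add atoms: isopropyl isocyanate, CC(C)N=C=O
Why: Amine-catalysed addition of the phenol to the isocyanate gives the secondary carbamate, a strong ortho-directing group that can later be removed under mild base.

Step 3
Reactants: 3 3-methoxy-5-(methoxymethoxy)phenyl N-(propan-2-yl)carbamate
Product: 7 5-methoxy-3-(methoxymethoxy)-2-(trimethylsilyl)phenyl N-(propan-2-yl)carbamate, via N-silyl carbamate 4 (not isolated), via aryllithium 5 (not isolated), via N-silyl C-silyl carbamate 6 (not isolated)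
Conditions: TBSOTf, TMEDA, Et2O, 0 °C → rt; n-BuLi, TMEDA, −78 °C; TMSCl, −78 °C → rt; aq. NaHSO4, 0 °C
Reagents that add atoms: chlorotrimethylsilane, C[Si](C)(C)Cl; tert-butyldimethylsilyl triflate, CC(C)(C)[Si](C)(C)OS(=O)(=O)C(F)(F)F (its silyl group is carried only by 4, 5 and 6 and is lost on work-up)
Why: Directed ortho-metalation: after N-silylation in the flask, the carbamate and the MOM ether, the two strongest directors on the ring, both flank C2, so deprotonation should occur there and not between carbamate and methyl ether. The low temperature suppresses the anionic Fries shift, TMSCl traps the aryllithium, and brief mild acid removes the N-silyl group.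

Step 4
Reactants: 7 5-methoxy-3-(methoxymethoxy)-2-(trimethylsilyl)phenyl N-(propan-2-yl)carbamate
Product: 9 5-methoxy-3-(methoxymethoxy)-2-(trimethylsilyl)phenyl trifluoromethanesulfonate, via silylphenol 8 (not isolated)
Conditions: Et2NH, DBU, MeCN, 40 °C; then PhNTf2, rt
Reagents that add atoms: N-phenylbis(trifluoromethanesulfonimide), O=S(=O)(N(c1ccccc1)S(=O)(=O)C(F)(F)F)C(F)(F)F
Why: E1cB cleavage of the N-monosubstituted carbamate (the isocyanate is trapped by Et2NH) frees the phenoxide, which is triflated in the same flask. The electron-rich silylphenol is never exposed to acid, and base leaves the C–Si bond and the MOM ether alone.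

Step 5
Reactants: 10 3,4-dihydroxybenzaldehyde
Product: 11 3-hydroxy-4-(methoxymethoxy)benzaldehyde
Conditions: K2CO3 (1.1 equiv), MOMCl (1.05 equiv), acetone, 0 °C → rt
Reagents that add atoms: chloromethyl methyl ether (MOMCl), COCCl
Why: Regioselective Williamson etherification: the 4-hydroxyl, para to the formyl group, is the more acidic, and its phenoxide is alkylated first.

Step 6
Reactants: 11 3-hydroxy-4-(methoxymethoxy)benzaldehyde
Product: 12 3-(benzyloxy)-4-(methoxymethoxy)benzaldehyde
Conditions: BnBr, K2CO3, DMF, rt
Reagents that add atoms: benzyl bromide, BrCc1ccccc1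
Why: Williamson benzylation of the remaining phenol; this marks O3' with the one group that survives acid and is removed by hydrogen.

Step 7
Reactants: 13 methyl glycolate (methyl 2-hydroxyacetate)
Product: 14 methyl 2-(methoxymethoxy)acetate
Conditions: MOMCl, i-Pr2NEt, CH2Cl2, 0 °C → rt
Reagents that add atoms: chloromethyl methyl ether (MOMCl), COCCl
Why: Standard acetal protection of a primary alcohol under non-nucleophilic amine base; the methyl ester is untouched.

Step 8
Reactants: 14 methyl 2-(methoxymethoxy)acetate; 12 3-(benzyloxy)-4-(methoxymethoxy)benzaldehyde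
Product: 16 methyl 3-[3-(benzyloxy)-4-(methoxymethoxy)phenyl]-3-hydroxy-2-(methoxymethoxy)propanoate (mixture of racemic diastereomers), via lithium enolate 15 (not isolated)
Conditions: LiN(i-Pr)2 (LDA), THF, −78 °C; then 12, −78 °C; aq. NH4Cl
Reagents that add atoms: none
Why: Aldol addition of an α-alkoxy ester lithium enolate to a non-enolisable aromatic aldehyde. Two stereocentres form without control, which does not matter because one is removed in step 9 and the other in step 10.

Step 9
Reactants: 16 methyl 3-[3-(benzyloxy)-4-(methoxymethoxy)phenyl]-3-hydroxy-2-(methoxymethoxy)propanoate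
Product: 17 methyl 3-[3-(benzyloxy)-4-(methoxymethoxy)phenyl]-2-(methoxymethoxy)-3-oxopropanoate (racemic)
Conditions: Dess–Martin periodinane (1.2 equiv), CH2Cl2, 0 °C → rt
Reagents that add atoms: none
Why: Dess–Martin oxidation of the benzylic secondary alcohol under near-neutral conditions that spare the acetals and the benzyl ether. The remaining stereocentre is enolisable and is taken on as the racemate.

Step 10
Reactants: 9 5-methoxy-3-(methoxymethoxy)-2-(trimethylsilyl)phenyl trifluoromethanesulfonate; 17 methyl 3-[3-(benzyloxy)-4-(methoxymethoxy)phenyl]-2-(methoxymethoxy)-3-oxopropanoate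
Product: 21 2-[3-(benzyloxy)-4-(methoxymethoxy)phenyl]-7-methoxy-3,5-bis(methoxymethoxy)-4H-chromen-4-one, via cesium enolate 18 (not isolated), via aryne 19 (not isolated), via aryl anion 20 (not isolated)
Conditions: CsF (3 equiv), THF, 65 °C; 9 (1.5 equiv) added slowly
Reagents that add atoms: none
Why: Proposed new method: fluoride removes the silyl group of 9 and triflate leaves, giving aryne 19, while 17 is present as its cesium enolate 18, a chelate in which the ketone-derived oxygen and the ester are cis (the E geometry by the sequence rules, because the α-oxygen outranks the ester carbon). The enolate oxygen adds to the aryne carbon remote from the MOM ether (future C8a), which places the charge of aryl anion 20 on C4a, next to and inductively stabilised by that ether. The anion then attacks the ester carbonyl six atoms away in a 6-exo-trig acyl substitution, methoxide leaves, and ring C is closed as the 3-alkoxy-4-pyranone with O1–C8a and C4–C4a newly formed. The closest known reaction type is the CsF-mediated annulation of arynes with methyl salicylates to xanthones (O-arylation, then intramolecular acyl substitution); what is new is an enolate oxygen in the role of the phenoxide, against the known tendency of β-keto esters to be arylated at carbon and to suffer insertion into their C–C bond. No stereocentre is formed (the one in racemic 17 disappears), and aryne regioselectivity is secured by the 3-alkoxy group, whose distortion of the triple bond directs nucleophiles to the distal carbon. O- over C-arylation is the selectivity not secured by precedent: it rests on the fully substituted, oxygen-bearing enolate carbon flanked by the ester and a twisted aroyl group, on the loose cesium ion pair, and on slow release of the aryne. THF is preferred to MeCN so that the aryl anion is not protonated by solvent before it closes, and the enolate geometries interconvert through the keto form, so the one that can cyclise is drained.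

Step 11
Reactants: 21 2-[3-(benzyloxy)-4-(methoxymethoxy)phenyl]-7-methoxy-3,5-bis(methoxymethoxy)-4H-chromen-4-one
Product: 22 2-[3-(benzyloxy)-4-hydroxyphenyl]-3,5-dihydroxy-7-methoxy-4H-chromen-4-one
Conditions: conc. HCl, MeOH–THF, 50 °C
Reagents that add atoms: none
Why: Acid-catalysed acetal exchange removes the three MOM groups together. Methanol in excess traps the methoxymethyl cation as dimethoxymethane before it can alkylate ring A, and the aryl benzyl ether is stable to these conditions.

Step 12
Reactants: 22 2-[3-(benzyloxy)-4-hydroxyphenyl]-3,5-dihydroxy-7-methoxy-4H-chromen-4-one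
Product: 23 2-[3-(benzyloxy)-4-(sulfooxy)phenyl]-7-methoxy-4-oxo-4H-chromene-3,5-diyl bis(hydrogen sulfate) (3'-O-benzylrhamnetin 3,5,4'-tri-O-sulfate)
Conditions: SO3·NMe3 (large excess), Et3N, MeCN, 100 °C (microwave)
Reagents that add atoms: sulfur trioxide–trimethylamine complex, C[N+](C)(C)S(=O)(=O)[O-]
Why: O-sulfonation of the three free hydroxyls by an amine–sulfur trioxide complex. Excess reagent, base and heating are needed to overcome the hydrogen bond of the 5-hydroxyl to the C4 carbonyl and the growing negative charge, and the benzyl ether keeps O3' out of the reaction.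

Step 13
Reactants: 23 3'-O-benzylrhamnetin 3,5,4'-tri-O-sulfate
Product: 24 rhamnetin 3,5,4'-tri-O-sulfate (2-[3-hydroxy-4-(sulfooxy)phenyl]-7-methoxy-4-oxo-4H-chromene-3,5-diyl bis(hydrogen sulfate))
Conditions: H2 (1 atm), 10% Pd/C, MeOH–H2O, rt
Reagents that add atoms: none
Why: Hydrogenolysis of the aryl benzyl ether under neutral conditions; sulfate monoester salts and the C2=C3 bond of the chromone are not expected to react at atmospheric pressure.

## Compound list

1 | 5-methoxyresorcinol (5-methoxybenzene-1,3-diol) | COc1cc(O)cc(O)c1 | starting material
2 | 3-methoxy-5-(methoxymethoxy)phenol | COCOc1cc(O)cc(OC)c1 | intermediate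
3 | 3-methoxy-5-(methoxymethoxy)phenyl N-(propan-2-yl)carbamate | COCOc1cc(OC)cc(OC(=O)NC(C)C)c1 | intermediate
4 | 3-methoxy-5-(methoxymethoxy)phenyl N-(tert-butyldimethylsilyl)-N-(propan-2-yl)carbamate | COCOc1cc(OC)cc(OC(=O)N(C(C)C)[Si](C)(C)C(C)(C)C)c1 | intermediate (not isolated)
5 | 2-lithio-5-methoxy-3-(methoxymethoxy)phenyl N-(tert-butyldimethylsilyl)-N-(propan-2-yl)carbamate | [Li]c1c(OCOC)cc(OC)cc1OC(=O)N(C(C)C)[Si](C)(C)C(C)(C)C | intermediate (not isolated)
6 | 5-methoxy-3-(methoxymethoxy)-2-(trimethylsilyl)phenyl N-(tert-butyldimethylsilyl)-N-(propan-2-yl)carbamate | COCOc1cc(OC)cc(OC(=O)N(C(C)C)[Si](C)(C)C(C)(C)C)c1[Si](C)(C)C | intermediate (not isolated)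
7 | 5-methoxy-3-(methoxymethoxy)-2-(trimethylsilyl)phenyl N-(propan-2-yl)carbamate | COCOc1cc(OC)cc(OC(=O)NC(C)C)c1[Si](C)(C)C | intermediate
8 | 5-methoxy-3-(methoxymethoxy)-2-(trimethylsilyl)phenol | COCOc1cc(OC)cc(O)c1[Si](C)(C)C | intermediate (not isolated)
9 | 5-methoxy-3-(methoxymethoxy)-2-(trimethylsilyl)phenyl trifluoromethanesulfonate | COCOc1cc(OC)cc(OS(=O)(=O)C(F)(F)F)c1[Si](C)(C)C | intermediate
10 | 3,4-dihydroxybenzaldehyde | O=Cc1ccc(O)c(O)c1 | starting material
11 | 3-hydroxy-4-(methoxymethoxy)benzaldehyde | COCOc1ccc(C=O)cc1O | intermediate
12 | 3-(benzyloxy)-4-(methoxymethoxy)benzaldehyde | COCOc1ccc(C=O)cc1OCc1ccccc1 | intermediate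
13 | methyl glycolate (methyl 2-hydroxyacetate) | COC(=O)CO | starting material
14 | methyl 2-(methoxymethoxy)acetate | COCOCC(=O)OC | intermediate
15 | lithium enolate of methyl 2-(methoxymethoxy)acetate | COCOC=C(OC)O[Li] | intermediate (not isolated)
16 | methyl 3-[3-(benzyloxy)-4-(methoxymethoxy)phenyl]-3-hydroxy-2-(methoxymethoxy)propanoate (mixture of racemic diastereomers) | COCOC(C(=O)OC)C(O)c1ccc(OCOC)c(OCc2ccccc2)c1 | intermediate
17 | methyl 3-[3-(benzyloxy)-4-(methoxymethoxy)phenyl]-2-(methoxymethoxy)-3-oxopropanoate (racemic) | COCOC(C(=O)OC)C(=O)c1ccc(OCOC)c(OCc2ccccc2)c1 | intermediate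
18 | cesium (E)-1-[3-(benzyloxy)-4-(methoxymethoxy)phenyl]-3-methoxy-2-(methoxymethoxy)-3-oxoprop-1-en-1-olate | COCO/C(C(=O)OC)=C(/O[Cs])c1ccc(OCOC)c(OCc2ccccc2)c1 | intermediate (not isolated)
19 | 5-methoxy-3-(methoxymethoxy)benzyne (1,2-didehydro-5-methoxy-3-(methoxymethoxy)benzene) | COCOC1=CC(OC)=CC#C1 | intermediate (not isolated)
20 | methyl (E)-3-[3-(benzyloxy)-4-(methoxymethoxy)phenyl]-3-[2-cesio-5-methoxy-3-(methoxymethoxy)phenoxy]-2-(methoxymethoxy)prop-2-enoate | COCO/C(C(=O)OC)=C(/Oc1cc(OC)cc(OCOC)c1[Cs])c1ccc(OCOC)c(OCc2ccccc2)c1 | intermediate (not isolated)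
21 | 2-[3-(benzyloxy)-4-(methoxymethoxy)phenyl]-7-methoxy-3,5-bis(methoxymethoxy)-4H-chromen-4-one | COCOc1ccc(-c2oc3cc(OC)cc(OCOC)c3c(=O)c2OCOC)cc1OCc1ccccc1 | intermediate
22 | 2-[3-(benzyloxy)-4-hydroxyphenyl]-3,5-dihydroxy-7-methoxy-4H-chromen-4-one | COc1cc(O)c2c(=O)c(O)c(-c3ccc(O)c(OCc4ccccc4)c3)oc2c1 | intermediate
23 | 3'-O-benzylrhamnetin 3,5,4'-tri-O-sulfate | COc1cc(OS(=O)(=O)O)c2c(=O)c(OS(=O)(=O)O)c(-c3ccc(OS(=O)(=O)O)c(OCc4ccccc4)c3)oc2c1 | intermediate
24 | rhamnetin 3,5,4'-tri-O-sulfate | COc1cc(OS(=O)(=O)O)c2c(=O)c(OS(=O)(=O)O)c(-c3ccc(OS(=O)(=O)O)c(O)c3)oc2c1 | target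

## Step count and risks

Total steps: 13. Longest linear sequence: 8 steps (1 → 2 → 3 → 7 → 9 → 21 → 22 → 23 → 24; the ring B line 10 → 11 → 12 → 16 → 17 → 21 → 24 is equally long).

**Step 10 (key step, Proposed new method).**
- *What may go wrong.* The enolate may be arylated at carbon and then suffer insertion into the C–C bond, the usual course for β-keto esters. O-arylation may occur from the enolate geometry that cannot reach the ester, ending in protonation. The aryl anion may be protonated before ring closure.
- *Fallback (known chemistry), from aldehyde 12 to triol 22.* The commercial 1-(2,6-dihydroxy-4-methoxyphenyl)ethan-1-one is converted into its mono-MOM ether, 1-[2-hydroxy-4-methoxy-6-(methoxymethoxy)phenyl]ethan-1-one F1 (MOMCl, K2CO3, acetone; the second hydroxyl stays chelated to the ketone). Claisen–Schmidt condensation of F1 with 12 (KOH, EtOH) gives the chalcone (2E)-3-[3-(benzyloxy)-4-(methoxymethoxy)phenyl]-1-[2-hydroxy-4-methoxy-6-(methoxymethoxy)phenyl]prop-2-en-1-one F2. Algar–Flynn–Oyamada oxidation (H2O2, aq. NaOH, MeOH) closes ring C with the C3 oxygen in place, giving 2-[3-(benzyloxy)-4-(methoxymethoxy)phenyl]-3-hydroxy-7-methoxy-5-(methoxymethoxy)-4H-chromen-4-one F3. Methanolic HCl as in step 11 then gives 22. This line forms O1–C2 instead of O1–C8a, and its known cost is partial diversion of 6'-alkoxychalcones to aurones.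

**Step 12.**
- *What may go wrong.* Sulfation may stall before the chelated 5-hydroxyl reacts, because of the hydrogen bond and the accumulating negative charge. The 3-sulfate may hydrolyse during isolation.
- *Fallback, from 22 to 23.* Compound 22 is treated with 2,2,2-trichloroethyl chlorosulfate (Et3N, DMAP, THF, with NaN(SiMe3)2 if the 5-oxygen lags) to give 3'-O-benzylrhamnetin 3,5,4'-tris(2,2,2-trichloroethyl sulfate) F4. This neutral diester builds up no charge and can be purified on silica. Zn and HCO2NH4 in MeOH then release the three sulfate monoesters by reductive elimination, giving 23.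

**Step 3.**
- *What may go wrong.* Lithiation may occur at the carbon between carbamate and methyl ether, giving the isomeric silane. The silyl triflate may activate the MOM acetal. The very electron-rich arylsilane may be protodesilylated on acidic work-up.
- *Fallback, from 1 to 9.* Both hydroxyls of 1 are carbamoylated (i-PrNCO, Et3N) to 5-methoxy-1,3-phenylene bis[N-(propan-2-yl)carbamate] F5. The sequence of step 3 now acts on a symmetric ring whose carbon between the two carbamates is flanked by the two strongest directors, giving 5-methoxy-2-(trimethylsilyl)-1,3-phenylene bis[N-(propan-2-yl)carbamate] F6. Et2NH and DBU free both phenoxides, and one equivalent of PhNTf2 gives 3-hydroxy-5-methoxy-2-(trimethylsilyl)phenyl trifluoromethanesulfonate F7; the first triflate deactivates the second phenoxide. MOMCl with i-Pr2NEt then gives 9. The acetal never meets the silyl triflate or the organolithium.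

**Step 13.**
- *What may go wrong.* Sulfate may be lost by hydrolysis if the medium turns acidic. Hydrogenolysis of the polyanion may be slow. The C2=C3 bond may be over-reduced on long exposure.
- *Fallback, from 22 to 24.* The diester F4 (made as in the fallback to step 12) is debenzylated as a neutral compound with BCl3 and pentamethylbenzene (CH2Cl2, −78 °C), giving rhamnetin 3,5,4'-tris(2,2,2-trichloroethyl sulfate) F8. Zn and HCO2NH4 in MeOH then release the three sulfates to give 24. No hydrogen and no hydrogenation catalyst meet the free sulfates.

## Further compounds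

F1 | step 10 | 1-[2-hydroxy-4-methoxy-6-(methoxymethoxy)phenyl]ethan-1-one | CC(=O)c1c(O)cc(OC)cc1OCOC
F2 | step 10 | (2E)-3-[3-(benzyloxy)-4-(methoxymethoxy)phenyl]-1-[2-hydroxy-4-methoxy-6-(methoxymethoxy)phenyl]prop-2-en-1-one | COCOc1ccc(/C=C/C(=O)c2c(O)cc(OC)cc2OCOC)cc1OCc1ccccc1
F3 | step 10 | 2-[3-(benzyloxy)-4-(methoxymethoxy)phenyl]-3-hydroxy-7-methoxy-5-(methoxymethoxy)-4H-chromen-4-one | COCOc1ccc(-c2oc3cc(OC)cc(OCOC)c3c(=O)c2O)cc1OCc1ccccc1
F4 | step 12 | 3'-O-benzylrhamnetin 3,5,4'-tris(2,2,2-trichloroethyl sulfate) | COc1cc(OS(=O)(=O)OCC(Cl)(Cl)Cl)c2c(=O)c(OS(=O)(=O)OCC(Cl)(Cl)Cl)c(-c3ccc(OS(=O)(=O)OCC(Cl)(Cl)Cl)c(OCc4ccccc4)c3)oc2c1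
F5 | step 3 | 5-methoxy-1,3-phenylene bis[N-(propan-2-yl)carbamate] | COc1cc(OC(=O)NC(C)C)cc(OC(=O)NC(C)C)c1
F6 | step 3 | 5-methoxy-2-(trimethylsilyl)-1,3-phenylene bis[N-(propan-2-yl)carbamate] | COc1cc(OC(=O)NC(C)C)c([Si](C)(C)C)c(OC(=O)NC(C)C)c1
F7 | step 3 | 3-hydroxy-5-methoxy-2-(trimethylsilyl)phenyl trifluoromethanesulfonate | COc1cc(O)c([Si](C)(C)C)c(OS(=O)(=O)C(F)(F)F)c1
F8 | step 13 | rhamnetin 3,5,4'-tris(2,2,2-trichloroethyl sulfate) | COc1cc(OS(=O)(=O)OCC(Cl)(Cl)Cl)c2c(=O)c(OS(=O)(=O)OCC(Cl)(Cl)Cl)c(-c3ccc(OS(=O)(=O)OCC(Cl)(Cl)Cl)c(O)c3)oc2c1
A1 | alternative 1 | 2-[3-(benzyloxy)-4-(methoxymethoxy)phenyl]-7-methoxy-5-(methoxymethoxy)-3-[2-(trimethylsilyl)ethoxy]-4H-chromen-4-one | C[Si](C)(C)CCOc1c(-c2ccc(OCOC)c(OCc3ccccc3)c2)oc2cc(OC)cc(OCOC)c2c1=O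
A2 | alternative 1 | 5-methoxy-3-(methoxymethoxy)-2-{[2-(trimethylsilyl)ethoxy](triphenyl-λ5-phosphanylidene)acetyl}phenyl 3-(benzyloxy)-4-(methoxymethoxy)benzoate | C[Si](C)(C)CCOC(=P(c1ccccc1)(c1ccccc1)c1ccccc1)C(=O)c1c(OCOC)cc(OC)cc1OC(=O)c1ccc(OCOC)c(OCc2ccccc2)c1
A3 | alternative 2 | 2-[3-hydroxy-4-(methoxymethoxy)phenyl]-7-methoxy-3,5-bis(methoxymethoxy)-4H-chromen-4-one | COCOc1ccc(-c2oc3cc(OC)cc(OCOC)c3c(=O)c2OCOC)cc1O
A4 | alternative 2 | 2-ethynyl-7-methoxy-3,5-bis(methoxymethoxy)-4H-chromen-4-one | C#Cc1oc2cc(OC)cc(OCOC)c2c(=O)c1OCOC
A5 | alternative 2 | 3-(methoxymethoxy)furan | COCOc1ccoc1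
A6 | alternative 3 | 2-[3-(benzyloxy)-4-(methoxymethoxy)phenyl]-5-hydroxy-7-methoxy-3-(methoxymethoxy)-4H-chromen-4-one | COCOc1ccc(-c2oc3cc(OC)cc(O)c3c(=O)c2OCOC)cc1OCc1ccccc1
A7 | alternative 3 | 4-{6-[3-(benzyloxy)-4-(methoxymethoxy)phenyl]-5-(methoxymethoxy)-4-oxo-4H-pyran-2-yl}-3-methoxycyclobut-2-en-1-one (racemic) | COC1=CC(=O)C1c1cc(=O)c(OCOC)c(-c2ccc(OCOC)c(OCc3ccccc3)c2)o1
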